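## Retrosynthetic overview

- The route rests on one feature of the ten-membered carbocycle: the C1 ketone is separated by C2 and C3 from the C4=C5 (Z) alkene (germacrane numbering). A cyclodec-4-ynone with this pattern is what is released when the C1–C5 fusion bond of a 4-oxo-1,5-epoxide in a five-membered ring (C1–C5) fused to a seven-membered ring (C5–C10, C1) is cut.
- After the fragmentation: O8 tigloate, syn hydrostannation/methylation of C4≡C5 (C15), oxidative closure of the C12–O6 lactone, acetonide removal.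
- Before the fragmentation: the epoxy ketone comes from the hydroazulenone, made by oxidative 1,3-transposition of a C1 tertiary allylic alcohol. That C1 hydroxyl first directs osmylation of C9=C10, and the seven-membered ring is closed by metathesis at C9=C10.
- Acyclic stage: C6–C7 by an Evans syn aldol between an enal from (S)-4-silyloxycyclopentenone (C1–C5, C3 stereocentre) and an imide from 2-methylenepropane-1,3-diol (C7, C8, C11–C13); C8 by Evans–Tishchenko reduction.
- Ring order: five-membered ring (chiral pool), seven-membered ring (step 15), ten-membered ring (step 22), lactone (step 29).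

Key step: step 22

Remark on the chemistry: the C4 carbinol and the C1–C5 epoxide in 27–30 are transient. They are written α (hydride anti to the C3 silyl ether, vanadium delivery syn to the C4 hydroxyl); either epoxide face should fragment to the same ynone 31. Germacrane numbering is used throughout.

## Route

Step 1
Reactants: 1 (S)-4-(tert-butyldimethylsilyloxy)cyclopent-2-en-1-one
Product: 2 (S)-4-(tert-butyldimethylsilyloxy)-2-iodocyclopent-2-en-1-one
Conditions: I2, pyridine, CH2Cl2, 0 °C → rt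
Reagents that add atoms: iodine, II
Why: α-Iodination of an enone (pyridine conjugate addition, enolate iodination, elimination) should place iodine on C5 without touching the C3 silyloxy stereocentre.

Step 2
Reactants: 2 (S)-4-(tert-butyldimethylsilyloxy)-2-iodocyclopent-2-en-1-one
Product: 3 (1S,4S)-4-(tert-butyldimethylsilyloxy)-2-iodo-1-(prop-1-en-2-yl)cyclopent-2-en-1-ol
Conditions: CH2=C(CH3)MgBr, CeCl3, THF, −78 °C
Reagents that add atoms: isopropenylmagnesium bromide, CC(=C)[Mg]Br
Why: Cerium-assisted 1,2-addition of the alkenyl Grignard reagent should occur anti to the C3 silyl ether, so the tertiary C1 hydroxyl ends cis to O3 (a relay centre used in step 16 and destroyed in step 18).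

Step 3
Reactants: 3 (1S,4S)-4-(tert-butyldimethylsilyloxy)-2-iodo-1-(prop-1-en-2-yl)cyclopent-2-en-1-ol
Product: 5 (3S,5S)-3-(tert-butyldimethylsilyloxy)-5-hydroxy-5-(prop-1-en-2-yl)cyclopent-1-ene-1-carbaldehyde, via dilithio species 4 (not isolated)
Conditions: MeLi (1 equiv), then t-BuLi (2 equiv), THF/Et2O, −78 °C; DMF; aq. NH4Cl
Reagents that add atoms: N,N-dimethylformamide, CN(C)C=O
Why: Deprotonation of the hydroxyl, iodine–lithium exchange and formylation of the alkenyllithium should install the C6 aldehyde on C5.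

Step 4
Reactants: 6 2-methylenepropane-1,3-diol
Product: 7 2-[(tert-butyldimethylsilyloxy)methyl]prop-2-en-1-ol
Conditions: NaH (1 equiv), THF, 0 °C; TBSCl (1 equiv)
Reagents that add atoms: tert-butyldimethylsilyl chloride, CC(C)(C)[Si](C)(C)Cl
Why: Monosilylation of a symmetrical diol through its poorly soluble monosodium alkoxide should give the mono-ether (future O12).

Step 5
Reactants: 7 2-[(tert-butyldimethylsilyloxy)methyl]prop-2-en-1-ol
Product: 8 {[2-(bromomethyl)prop-2-en-1-yl]oxy}(tert-butyl)dimethylsilane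
Conditions: CBr4, PPh3, CH2Cl2, 0 °C
Reagents that add atoms: tetrabromomethane, BrC(Br)(Br)Br
Why: The Appel reaction converts the primary allylic alcohol into the bromide under neutral conditions that spare the silyl ether.

Step 6
Reactants: 8 {[2-(bromomethyl)prop-2-en-1-yl]oxy}(tert-butyl)dimethylsilane
Product: 10 3-[(tert-butyldimethylsilyloxy)methyl]but-3-enoic acid, via allylic Grignard reagent 9 (not isolated)
Conditions: Mg, THF, 0 °C (slow addition); CO2, −40 → 0 °C; aq. citric acid
Reagents that add atoms: carbon dioxide, O=C=O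
Why: Carboxylation of an allylic Grignard reagent whose two termini are identical should give the β,γ-unsaturated acid (C8, C7, C11–C13) without a regiochemical issue.

Step 7
Reactants: 10 3-[(tert-butyldimethylsilyloxy)methyl]but-3-enoic acid; 11 (S)-4-benzyloxazolidin-2-one
Product: 13 (S)-4-benzyl-3-{3-[(tert-butyldimethylsilyloxy)methyl]but-3-enoyl}oxazolidin-2-one, via mixed pivalic anhydride 12 (not isolated)
Conditions: PivCl, Et3N, THF, −20 °C; then 11, LiCl, rt
Reagents that add atoms: none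
Why: N-Acylation of the oxazolidinone by the mixed anhydride (lithium chloride-assisted) should attach the auxiliary under conditions mild enough to keep the alkene out of conjugation.

Step 8
Reactants: 13 (S)-4-benzyl-3-{3-[(tert-butyldimethylsilyloxy)methyl]but-3-enoyl}oxazolidin-2-one; 5 (3S,5S)-3-(tert-butyldimethylsilyloxy)-5-hydroxy-5-(prop-1-en-2-yl)cyclopent-1-ene-1-carbaldehyde
Product: 15 syn-aldol imide, via boron enolate 14 (not isolated)
Conditions: Bu2BOTf, i-Pr2NEt, CH2Cl2, −78 → 0 °C (2 equiv enolate); 5, −78 → −20 °C; pH 7 buffer, MeOH, H2O2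
Reagents that add atoms: none
Why: In this Evans syn aldol the (Z)-boron enolate reacts at its α-carbon through a Zimmerman–Traxler chair on the face away from the benzyl group, which should set C6 (carbinol) and C7 syn and in the absolute sense of the target.

Step 9
Reactants: 15 syn-aldol imide
Product: 16 Weinreb amide
Conditions: MeNHOMe·HCl, AlMe3, CH2Cl2, −20 → 0 °C
Reagents that add atoms: N,O-dimethylhydroxylamine hydrochloride, CNOC.Cl
Why: Aluminium amide transamination of the imide, assisted by the free β-hydroxyl, should release the auxiliary and give the Weinreb amide at C8 without epimerising C7.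

Step 10
Reactants: 16 Weinreb amide
Product: 17 β-hydroxy vinyl ketone
Conditions: CH2=CHMgBr (5 equiv), THF, −78 → 0 °C; inverse quench into cold aq. NH4Cl
Reagents that add atoms: vinylmagnesium bromide, C=C[Mg]Br
Why: Weinreb ketone synthesis stops at the ketone through the chelated tetrahedral intermediate and brings in C9 as a vinyl group.

Step 11
Reactants: 17 β-hydroxy vinyl ketone
Product: 18 anti-1,3-diol 6-monoacetate
Conditions: SmI2 (0.3 equiv, premixed with CH3CHO), CH3CHO (6 equiv), THF, −10 °C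
Reagents that add atoms: acetaldehyde, CC=O
Why: In the Evans–Tishchenko reduction, hydride is delivered within the samarium-bound hemiacetal of the C6 hydroxyl, which should set C8 1,3-anti to C6 and leave O6 as acetate and O8 free.

Step 12
Reactants: 18 anti-1,3-diol 6-monoacetate
Product: 19 8-O-(4-methoxybenzyl) ether
Conditions: 2-(4-methoxybenzyloxy)-4-methylquinoline, MeOTf, MgO, PhCF3, 0 °C → rt
Reagents that add atoms: 2-(4-methoxybenzyloxy)-4-methylquinoline, COc1ccc(COc2cc(C)c3ccccc3n2)cc1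
Why: Benzyl transfer from the N-methylquinolinium salt formed in the flask etherifies O8 under neutral conditions, avoiding acyl migration and ionisation of the bis-allylic C1 alcohol.

Step 13
Reactants: 19 8-O-(4-methoxybenzyl) ether
Product: 20 C6 alcohol
Conditions: K2CO3, MeOH, 0 °C → rt
Reagents that add atoms: none
Why: Transesterification with methoxide removes the acetate; no other ester is present.

Step 14
Reactants: 20 C6 alcohol
Product: 21 metathesis precursor (6-O-triisopropylsilyl ether)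
Conditions: TIPSOTf, 2,6-lutidine, CH2Cl2, −78 → 0 °C
Reagents that add atoms: triisopropylsilyl trifluoromethanesulfonate, CC(C)[Si](C(C)C)(C(C)C)OS(=O)(=O)C(F)(F)F
Why: Silylation should take the secondary C6 hydroxyl and leave the hindered tertiary C1 hydroxyl free.

Step 15
Reactants: 21 metathesis precursor (6-O-triisopropylsilyl ether)
Product: 22 bicyclic dienol
Conditions: second-generation Hoveyda–Grubbs catalyst RuCl2(H2IMes)(=CH-C6H4-2-OiPr) (10 mol%), toluene, 80 °C, high dilution
Reagents that add atoms: none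
Why: Ring-closing metathesis between the C8 vinyl and the C1 isopropenyl group should close the seven-membered ring at C9=C10 (necessarily cis in the ring); the other alkenes could only give a four-membered ring or a tetrasubstituted alkene.

Step 16
Reactants: 22 bicyclic dienol
Product: 24 C1,C9,C10 triol, via osmate ester 23 (not isolated)
Conditions: OsO4 (1.05 equiv), TMEDA, CH2Cl2, −78 °C; then aq. Na2SO3, THF, 40 °C
Reagents that add atoms: osmium tetroxide, O=[Os](=O)(=O)=O
Why: Hydrogen-bond-directed dihydroxylation: the OsO4–diamine complex is delivered by the tertiary C1 hydroxyl to the adjacent C9=C10 alkene on the hydroxyl face, which should set O9 and O10 cis to each other and α; C4=C5 is shielded by the two flanking silyl ethers and C11=C13 lacks a directing group.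

Step 17
Reactants: 24 C1,C9,C10 triol
Product: 25 9,10-acetonide tertiary allylic alcohol
Conditions: 2-methoxypropene, PPTS (cat.), CH2Cl2, 0 °C
Reagents that add atoms: 2-methoxypropene, COC(C)=C
Why: Acid-catalysed ketalisation should engage the secondary/tertiary cis-diol at C9/C10 in preference to the di-tertiary C1/C10 pair, leaving the C1 hydroxyl free.

Step 18
Reactants: 25 9,10-acetonide tertiary allylic alcohol
Product: 26 hydroazulenone
Conditions: [C5H5NH][CrO3Cl] (pyridinium chlorochromate), NaOAc, 4 Å MS, CH2Cl2, rt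
Reagents that add atoms: pyridinium chlorochromate, [O-][Cr](=O)(=O)Cl.c1cc[nH+]cc1
Why: In the Dauben–Babler oxidative transposition the chromate ester of the C1 alcohol shifts [3,3] to C4 and is oxidised, giving the C4 ketone and the C1=C5 fusion alkene; only one allylic system remains, so the direction is unambiguous and the C3 centre is untouched.

Step 19
Reactants: 26 hydroazulenone
Product: 27 C4 allylic alcohol
Conditions: NaBH4, CeCl3·7H2O, MeOH, −40 °C
Reagents that add atoms: none
Why: Luche 1,2-reduction should give the allylic alcohol (hydride anti to the C3 silyl ether), avoiding base on the α'-silyloxy ketone; the C4 configuration is immaterial.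

Step 20
Reactants: 27 C4 allylic alcohol
Product: 28 epoxy alcohol
Conditions: VO(acac)2 (5 mol%), t-BuOOH, CH2Cl2, 0 °C → rt
Reagents that add atoms: tert-butyl hydroperoxide, CC(C)(C)OO
Why: Vanadium-catalysed hydroxyl-directed epoxidation delivers oxygen syn to the C4 hydroxyl onto the tetrasubstituted C1=C5 alkene, which is too hindered for reliable nucleophilic epoxidation; the unactivated C11=C13 alkene should not react.

Step 21
Reactants: 28 epoxy alcohol
Product: 29 hydroazulenone fusion epoxide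
Conditions: Dess–Martin periodinane, NaHCO3, CH2Cl2, 0 °C → rt
Reagents that add atoms: none
Why: Dess–Martin oxidation of the secondary carbinol under buffered conditions should give the α,β-epoxy ketone without epimerising C3 or opening the epoxide.

Step 22
Reactants: 29 hydroazulenone fusion epoxide
Product: 31 ten-membered 4-ynone, via tosylhydrazone 30 (not isolated)
Conditions: TsNHNH2 (1.2 equiv), AcOH/CH2Cl2 (1:2), −20 °C → rt
Reagents that add atoms: none
Why: Condensation at the only carbonyl (C4) gives tosylhydrazone 30, whose N–H tautomer or conjugate base opens the C5–O bond of the epoxide to an azoalkene carrying the oxygen on C1. Grob-type fragmentation follows: the C1 oxygen becomes the carbonyl, the C1–C5 σ-bond breaks, C4–C5 becomes the alkyne, and N2 and toluenesulfinate leave. This is the Eschenmoser–Tanabe fragmentation, known for ring-fused epoxy cyclopentanones giving cycloalkynones, here applied to a more oxygenated bicycle. No ring is closed by bond formation: the ten-membered ring appears when the bond shared by the five- and seven-membered rings is cut, and no stereocentre is created. The step needs hydrazone formation and fragmentation to outrun acid opening of the tertiary epoxide and β-elimination of the C3 silyl ether from the product; the single ketone, the deactivation of the epoxide by the adjacent C=N, the low temperature and the weak acid should secure this. Loss of N2 makes the fragmentation irreversible, and C3 and C6–C10 are spectators.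

Step 23
Reactants: 31 ten-membered 4-ynone
Product: 32 C8 alcohol
Conditions: DDQ, CH2Cl2/pH 7 buffer (10:1), 0 °C
Reagents that add atoms: none
Why: Oxidative cleavage of the 4-methoxybenzyl ether frees only O8; silyl ethers, acetonide and alkyne are inert to DDQ.

Step 24
Reactants: 32 C8 alcohol
Product: 33 C8 tigloate
Conditions: (E)-2-methylbut-2-enoyl chloride, pyridine, DMAP (cat.), CH2Cl2, 0 °C → rt
Reagents that add atoms: (E)-2-methylbut-2-enoyl chloride, C/C=C(\C)C(Cl)=O
Why: DMAP-catalysed acylation of the only free hydroxyl installs the tigloate while O3 is still silylated, so no O3/O8 selectivity is needed.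

Step 25
Reactants: 33 C8 tigloate
Product: 34 C3,C12 diol
Conditions: HF·pyridine, pyridine, THF, 0 °C → rt
Reagents that add atoms: none
Why: Fluoride-mediated desilylation removes the primary and the secondary tert-butyldimethylsilyl ethers much faster than the hindered secondary triisopropylsilyl ether at O6, which must stay for the next step.

Step 26
Reactants: 34 C3,C12 diol
Product: 35 C4 alkenylstannane
Conditions: Bu3SnH, Pd(PPh3)2Cl2 (5 mol%), THF, 0 °C
Reagents that add atoms: tributyltin hydride, CCCC[SnH](CCCC)CCCC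
Why: Palladium-catalysed hydrostannation is a syn addition, which in a ten-membered ring can only give the cis alkene; tin should go to C4, next to the free C3 carbinol and away from the bulky C6 silyl ether, with hydrogen on C5.

Step 27
Reactants: 35 C4 alkenylstannane
Product: 36 C4-methyl (Z)-alkene
Conditions: MeI, Pd(PPh3)4 (5 mol%), Cu(O2CC4H3S) (copper thiophene-2-carboxylate), [NBu4][Ph2PO2], DMF, rt
Reagents that add atoms: iodomethane, CI
Why: Copper-assisted Stille methylation replaces tin by methyl (C15) with retention of alkene geometry and tolerates the free hydroxyls, the ketone and the ester.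

Step 28
Reactants: 36 C4-methyl (Z)-alkene
Product: 37 C3,C6,C12 triol
Conditions: TBAF, AcOH (1:1), THF, 0 °C → rt
Reagents that add atoms: none
Why: Buffered fluoride removes the triisopropylsilyl ether at O6 without triggering retro-aldol or elimination of the β-hydroxy ketone.

Step 29
Reactants: 37 C3,C6,C12 triol
Product: 40 lactone acetonide, via enal 38 (not isolated), via lactol 39 (not isolated)
Conditions: TEMPO (20 mol%), PhI(OAc)2 (2.5 equiv), CH2Cl2, rt
Reagents that add atoms: none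
Why: Oxoammonium oxidation takes the primary allylic C12 alcohol to the enal, which is trapped by O6 as the lactol and oxidised on to the α-methylene-γ-lactone; the secondary C3 alcohol reacts much more slowly and the acetonide protects the diol from glycol cleavage.

Step 30
Reactants: 40 lactone acetonide
Product: 41 CNP0106709.2
Conditions: TFA/H2O (4:1), CH2Cl2, 0 °C
Reagents that add atoms: none
Why: Acid hydrolysis of the acetonide at low temperature should release the C9/C10 diol while the tigloate, the lactone and the allylic C3 alcohol survive.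

## Compound list

1 | (S)-4-(tert-butyldimethylsilyloxy)cyclopent-2-en-1-one | O=C1C=C[C@@H](O[Si](C)(C)C(C)(C)C)C1 | starting material
2 | (S)-4-(tert-butyldimethylsilyloxy)-2-iodocyclopent-2-en-1-one | O=C1C(I)=C[C@@H](O[Si](C)(C)C(C)(C)C)C1 | intermediate
3 | (1S,4S)-4-(tert-butyldimethylsilyloxy)-2-iodo-1-(prop-1-en-2-yl)cyclopent-2-en-1-ol (OH cis to silyloxy) | CC(=C)[C@]1(O)C(I)=C[C@@H](O[Si](C)(C)C(C)(C)C)C1 | intermediate
4 | dilithio species (lithium alkoxide, C5 alkenyllithium) of 3 | CC(=C)[C@]1(O[Li])C([Li])=C[C@@H](O[Si](C)(C)C(C)(C)C)C1 | intermediate (not isolated)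
5 | (3S,5S)-3-(tert-butyldimethylsilyloxy)-5-hydroxy-5-(prop-1-en-2-yl)cyclopent-1-ene-1-carbaldehyde | CC(=C)[C@]1(O)C(C=O)=C[C@@H](O[Si](C)(C)C(C)(C)C)C1 | intermediate
6 | 2-methylenepropane-1,3-diol | C=C(CO)CO | starting material
7 | 2-[(tert-butyldimethylsilyloxy)methyl]prop-2-en-1-ol | C=C(CO)CO[Si](C)(C)C(C)(C)C | intermediate
8 | {[2-(bromomethyl)prop-2-en-1-yl]oxy}(tert-butyl)dimethylsilane | C=C(CBr)CO[Si](C)(C)C(C)(C)C | intermediate
9 | allylic Grignard reagent from 8 | C=C(C[Mg]Br)CO[Si](C)(C)C(C)(C)C | intermediate (not isolated)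
10 | 3-[(tert-butyldimethylsilyloxy)methyl]but-3-enoic acid | OC(=O)CC(=C)CO[Si](C)(C)C(C)(C)C | intermediate
11 | (S)-4-benzyloxazolidin-2-one | O=C1OC[C@H](Cc2ccccc2)N1 | starting material
12 | mixed pivalic anhydride of 10 | CC(C)(C)C(=O)OC(=O)CC(=C)CO[Si](C)(C)C(C)(C)C | intermediate (not isolated)
13 | (S)-4-benzyl-3-{3-[(tert-butyldimethylsilyloxy)methyl]but-3-enoyl}oxazolidin-2-one | O=C1OC[C@H](Cc2ccccc2)N1C(=O)CC(=C)CO[Si](C)(C)C(C)(C)C | intermediate
14 | (Z)-dibutylboron enolate of 13 | O=C1OC[C@H](Cc2ccccc2)N1/C(OB(CCCC)CCCC)=C/C(=C)CO[Si](C)(C)C(C)(C)C | intermediate (not isolated)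
15 | syn-aldol imide: C8 acyl oxazolidinone, C7 bearing the 3-silyloxyprop-1-en-2-yl group, C6 carbinol on C5 of the cyclopentene (C6, C7 as in 41) | O=C1OC[C@H](Cc2ccccc2)N1C(=O)[C@@H](C(=C)CO[Si](C)(C)C(C)(C)C)[C@H](O)C3=C[C@@H](O[Si](C)(C)C(C)(C)C)C[C@]3(O)C(C)=C | intermediate
16 | Weinreb amide (C8 N-methoxy-N-methylamide of 15) | CON(C)C(=O)[C@@H](C(=C)CO[Si](C)(C)C(C)(C)C)[C@H](O)C1=C[C@@H](O[Si](C)(C)C(C)(C)C)C[C@]1(O)C(C)=C | intermediate
17 | β-hydroxy vinyl ketone (C8 ketone, C9 vinyl) | C=CC(=O)[C@@H](C(=C)CO[Si](C)(C)C(C)(C)C)[C@H](O)C1=C[C@@H](O[Si](C)(C)C(C)(C)C)C[C@]1(O)C(C)=C | intermediate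
18 | anti-1,3-diol 6-monoacetate (C8 carbinol as in 41) | C=C[C@@H](O)[C@@H](C(=C)CO[Si](C)(C)C(C)(C)C)[C@H](OC(C)=O)C1=C[C@@H](O[Si](C)(C)C(C)(C)C)C[C@]1(O)C(C)=C | intermediate
19 | 8-O-(4-methoxybenzyl) ether, 6-O-acetate | C=C[C@@H](OCc2ccc(OC)cc2)[C@@H](C(=C)CO[Si](C)(C)C(C)(C)C)[C@H](OC(C)=O)C1=C[C@@H](O[Si](C)(C)C(C)(C)C)C[C@]1(O)C(C)=C | intermediate
20 | C6 alcohol (8-O-4-methoxybenzyl) | C=C[C@@H](OCc2ccc(OC)cc2)[C@@H](C(=C)CO[Si](C)(C)C(C)(C)C)[C@H](O)C1=C[C@@H](O[Si](C)(C)C(C)(C)C)C[C@]1(O)C(C)=C | intermediate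
21 | metathesis precursor (6-O-triisopropylsilyl, 8-O-4-methoxybenzyl, free C1 OH) | C=C[C@@H](OCc2ccc(OC)cc2)[C@@H](C(=C)CO[Si](C)(C)C(C)(C)C)[C@H](O[Si](C(C)C)(C(C)C)C(C)C)C1=C[C@@H](O[Si](C)(C)C(C)(C)C)C[C@]1(O)C(C)=C | intermediate
22 | bicyclic dienol (C4=C5 and C9=C10 alkenes, C1 tertiary alcohol) | CC(C)[Si](C(C)C)(C(C)C)O[C@H]1[C@H](C(=C)CO[Si](C)(C)C(C)(C)C)[C@H](OCc2ccc(OC)cc2)C=C(C)[C@@]3(O)C[C@H](O[Si](C)(C)C(C)(C)C)C=C13 | intermediate
23 | osmate ester (C9,C10 glycolate of hexavalent osmium, TMEDA chelate) | CC(C)[Si](C(C)C)(C(C)C)O[C@H]1[C@H](C(=C)CO[Si](C)(C)C(C)(C)C)[C@H](OCc2ccc(OC)cc2)[C@@H]4O[Os-2]5(=O)(=O)([N+](C)(C)CC[N+]5(C)C)O[C@]4(C)[C@@]3(O)C[C@H](O[Si](C)(C)C(C)(C)C)C=C13 | intermediate (not isolated)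
24 | C1,C9,C10 triol (all three hydroxyls on the α face) | CC(C)[Si](C(C)C)(C(C)C)O[C@H]1[C@H](C(=C)CO[Si](C)(C)C(C)(C)C)[C@H](OCc2ccc(OC)cc2)[C@H](O)[C@](C)(O)[C@@]3(O)C[C@H](O[Si](C)(C)C(C)(C)C)C=C13 | intermediate
25 | 9,10-acetonide tertiary allylic alcohol | CC(C)[Si](C(C)C)(C(C)C)O[C@H]1[C@H](C(=C)CO[Si](C)(C)C(C)(C)C)[C@H](OCc2ccc(OC)cc2)[C@@H]4OC(C)(C)O[C@]4(C)[C@@]3(O)C[C@H](O[Si](C)(C)C(C)(C)C)C=C13 | intermediate
26 | hydroazulenone (C4 ketone, C1=C5 fusion alkene) | CC(C)[Si](C(C)C)(C(C)C)O[C@H]1[C@H](C(=C)CO[Si](C)(C)C(C)(C)C)[C@H](OCc2ccc(OC)cc2)[C@@H]4OC(C)(C)O[C@]4(C)C3=C1C(=O)[C@@H](O[Si](C)(C)C(C)(C)C)C3 | intermediate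
27 | C4 allylic alcohol (OH cis to O3) | CC(C)[Si](C(C)C)(C(C)C)O[C@H]1[C@H](C(=C)CO[Si](C)(C)C(C)(C)C)[C@H](OCc2ccc(OC)cc2)[C@@H]4OC(C)(C)O[C@]4(C)C3=C1[C@@H](O)[C@@H](O[Si](C)(C)C(C)(C)C)C3 | intermediate
28 | epoxy alcohol (C1–C5 epoxide syn to C4 OH) | CC(C)[Si](C(C)C)(C(C)C)O[C@@H]2[C@]3(O4)[C@@H](O)[C@@H](O[Si](C)(C)C(C)(C)C)C[C@]34[C@@]5(C)OC(C)(C)O[C@H]5[C@@H](OCc6ccc(OC)cc6)[C@H]2C(=C)CO[Si](C)(C)C(C)(C)C | intermediate
29 | hydroazulenone fusion epoxide (key-step precursor) | CC(C)[Si](C(C)C)(C(C)C)O[C@@H]2[C@]3(O4)C(=O)[C@@H](O[Si](C)(C)C(C)(C)C)C[C@]34[C@@]5(C)OC(C)(C)O[C@H]5[C@@H](OCc6ccc(OC)cc6)[C@H]2C(=C)CO[Si](C)(C)C(C)(C)C | intermediate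
30 | C4 tosylhydrazone of 29 | CC(C)[Si](C(C)C)(C(C)C)O[C@@H]2[C@]3(O4)C(=NNS(=O)(=O)c7ccc(C)cc7)[C@@H](O[Si](C)(C)C(C)(C)C)C[C@]34[C@@]5(C)OC(C)(C)O[C@H]5[C@@H](OCc6ccc(OC)cc6)[C@H]2C(=C)CO[Si](C)(C)C(C)(C)C | intermediate (not isolated)
31 | ten-membered 4-ynone (C1 ketone, C4≡C5 alkyne; key-step product) | CC(C)[Si](C(C)C)(C(C)C)O[C@@H]2C#C[C@@H](O[Si](C)(C)C(C)(C)C)CC(=O)[C@@]3(C)OC(C)(C)O[C@H]3[C@@H](OCc4ccc(OC)cc4)[C@H]2C(=C)CO[Si](C)(C)C(C)(C)C | intermediate
32 | C8 alcohol | CC(C)[Si](C(C)C)(C(C)C)O[C@@H]2C#C[C@@H](O[Si](C)(C)C(C)(C)C)CC(=O)[C@@]3(C)OC(C)(C)O[C@H]3[C@@H](O)[C@H]2C(=C)CO[Si](C)(C)C(C)(C)C | intermediate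
33 | C8 tigloate | CC(C)[Si](C(C)C)(C(C)C)O[C@@H]2C#C[C@@H](O[Si](C)(C)C(C)(C)C)CC(=O)[C@@]3(C)OC(C)(C)O[C@H]3[C@@H](OC(=O)/C(C)=C/C)[C@H]2C(=C)CO[Si](C)(C)C(C)(C)C | intermediate
34 | C3,C12 diol (6-O-triisopropylsilyl) | CC(C)[Si](C(C)C)(C(C)C)O[C@@H]2C#C[C@@H](O)CC(=O)[C@@]3(C)OC(C)(C)O[C@H]3[C@@H](OC(=O)/C(C)=C/C)[C@H]2C(=C)CO | intermediate
35 | C4 alkenylstannane (cis ring alkene, H on C5) | CC(C)[Si](C(C)C)(C(C)C)O[C@@H]2/C=C(/[Sn](CCCC)(CCCC)CCCC)[C@@H](O)CC(=O)[C@@]3(C)OC(C)(C)O[C@H]3[C@@H](OC(=O)/C(C)=C/C)[C@H]2C(=C)CO | intermediate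
36 | C4-methyl (Z)-alkene | CC(C)[Si](C(C)C)(C(C)C)O[C@@H]2/C=C(/C)[C@@H](O)CC(=O)[C@@]3(C)OC(C)(C)O[C@H]3[C@@H](OC(=O)/C(C)=C/C)[C@H]2C(=C)CO | intermediate
37 | C3,C6,C12 triol | O[C@@H]2/C=C(/C)[C@@H](O)CC(=O)[C@@]3(C)OC(C)(C)O[C@H]3[C@@H](OC(=O)/C(C)=C/C)[C@H]2C(=C)CO | intermediate
38 | C12 enal | O[C@@H]2/C=C(/C)[C@@H](O)CC(=O)[C@@]3(C)OC(C)(C)O[C@H]3[C@@H](OC(=O)/C(C)=C/C)[C@H]2C(=C)C=O | intermediate (not isolated)
39 | C12 lactol | C=C1C(O)O[C@@H]2/C=C(/C)[C@@H](O)CC(=O)[C@@]3(C)OC(C)(C)O[C@H]3[C@@H](OC(=O)/C(C)=C/C)[C@@H]12 | intermediate (not isolated)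
40 | lactone acetonide | C=C1C(=O)O[C@@H]2/C=C(/C)[C@@H](O)CC(=O)[C@@]3(C)OC(C)(C)O[C@H]3[C@@H](OC(=O)/C(C)=C/C)[C@@H]12 | intermediate
41 | CNP0106709.2 (3S,4Z,6R,7S,8S,9S,10S) | C=C1C(=O)O[C@@H]2/C=C(/C)[C@@H](O)CC(=O)[C@@](C)(O)[C@@H](O)[C@@H](OC(=O)/C(C)=C/C)[C@@H]12 | target

## Step count and risks

Total: 30 steps. Longest linear sequence: 27 steps (6 → 41, steps 4–30).

Steps most likely to fail:

1. Step 22 (fragmentation). The C4 carbonyl is flanked by the epoxide carbon and the silyloxy carbon, so hydrazone formation may be slow; acid may then open the tertiary epoxide, or the C3 silyl ether may be lost by β-elimination from the ynone. Fallback, from 29 back to 31: 29 is condensed with 1-amino-2-phenylaziridine (as its acetate salt, CH2Cl2, 0 °C) to the aziridinyl hydrazone F1. Warming F1 in toluene should expel styrene and N2 and fragment the epoxide thermally, with no acid, base or sulfinate present.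

2. Step 16 (directed dihydroxylation). The osmium reagent may attack anti to the C8 ether despite the hydrogen bond, or react at C4=C5 or C11=C13. Fallback, from 22 back to 24: vanadium-catalysed epoxidation (VO(acac)2, t-BuOOH), directed by the C1 hydroxyl, should give the α-epoxide F2. Halide-catalysed CO2 insertion (LiBr, CO2, DMF, 80 °C) proceeds by double inversion and should give the cis cyclic carbonate F3 on the same face. Methanolysis (K2CO3, MeOH) then gives triol 24.

3. Step 26 (hydrostannation). Both alkyne carbons carry a propargylic oxygen, so tin may add unselectively, and the tin hydride may also reduce the tigloate. Fallback, from 34 back to 36: platinum-catalysed hydrosilylation (Et3SiH, Pt2[(CH2=CHSiMe2)2O]3, P(t-Bu)3, THF) is a syn addition governed by sterics and should place silicon on C4, remote from the C6 silyl ether, giving alkenylsilane F4. Iododesilylation with retention (N-iodosuccinimide, 2,6-lutidine, (CF3)2CHOH, 0 °C) gives alkenyl iodide F5, and Negishi methylation (Me2Zn, Pd(PtBu3)2, THF) gives 36.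

Further compounds
F1 | step 22 | aziridinyl hydrazone of 29 (C4=N–N-(2-phenylaziridin-1-yl)) | CC(C)[Si](C(C)C)(C(C)C)O[C@@H]2[C@]3(O4)C(=NN7CC7c8ccccc8)[C@@H](O[Si](C)(C)C(C)(C)C)C[C@]34[C@@]5(C)OC(C)(C)O[C@H]5[C@@H](OCc6ccc(OC)cc6)[C@H]2C(=C)CO[Si](C)(C)C(C)(C)C
F2 | step 16 | C9,C10 α-epoxide of 22 | CC(C)[Si](C(C)C)(C(C)C)O[C@H]1[C@H](C(=C)CO[Si](C)(C)C(C)(C)C)[C@H](OCc2ccc(OC)cc2)[C@@H]4O[C@]4(C)[C@@]3(O)C[C@H](O[Si](C)(C)C(C)(C)C)C=C13
F3 | step 16 | C9,C10 cis cyclic carbonate | CC(C)[Si](C(C)C)(C(C)C)O[C@H]1[C@H](C(=C)CO[Si](C)(C)C(C)(C)C)[C@H](OCc2ccc(OC)cc2)[C@@H]4OC(=O)O[C@]4(C)[C@@]3(O)C[C@H](O[Si](C)(C)C(C)(C)C)C=C13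
F4 | step 26 | C4 triethylsilyl alkene | CC(C)[Si](C(C)C)(C(C)C)O[C@@H]2/C=C(/[Si](CC)(CC)CC)[C@@H](O)CC(=O)[C@@]3(C)OC(C)(C)O[C@H]3[C@@H](OC(=O)/C(C)=C/C)[C@H]2C(=C)CO
F5 | step 26 | C4 iodoalkene | CC(C)[Si](C(C)C)(C(C)C)O[C@@H]2/C=C(/I)[C@@H](O)CC(=O)[C@@]3(C)OC(C)(C)O[C@H]3[C@@H](OC(=O)/C(C)=C/C)[C@H]2C(=C)CO
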